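## Structural features

The target is a dimer of two isoflavans joined by one C–C bond. C4 of the first chroman (benzo ring A fused to pyran ring C) carries the central ring D, and ring D is also the 3-aryl group of the second chroman (pyran ring E fused to benzo ring F). Ring C bears the 2-hydroxy-4-methoxyphenyl ring B on C3, so C3 and C4 are neighbouring stereocentres, trans to each other, (3S,4R). The third stereocentre, (3S) in ring E, sits meta to C4 across ring D and can neither help nor disturb much. All four phenols lie on resorcinol-type rings, which makes the free compound sensitive to oxidants and electrophiles, so they are carried as benzyl ethers and released last. C4 is a doubly benzylic methine between oxygenated arenes; a leaving group on it ionises very easily, which is a liability for handling but the basis of the plan. The real difficulty is the C3–C4 bond between two carbons that each carry an ortho-oxygenated aryl group, together with the absolute configuration at C4, which cannot be repaired once set, whereas C3 can be epimerised while C2 is a carbonyl. The key step uses the fact that O1, C8a, C4a and C4 form a masked ortho-quinone methide with ring D already on the methide carbon, while C2, C3 and ring B form an arylacetic acid. Joining C3 to C4 and O1 to C2 closes ring C.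

## Logic of the disconnections

28 to 27: the four O–benzyl bonds are cut. Free resorcinol phenols would compete as nucleophiles and acids in every late step, and one kind of protecting group allows one final operation. The gain is robustness, not skeleton. The forward step must leave both chroman C–O bonds and the C4–H bond alone, which holds because none of them is a benzylic carbon–heteroatom bond.

27 to 26: O1–C2 of ring C is cut. An aryl alkyl ether to a non-stereogenic primary carbon is the safest ring bond to form last. This opens ring C to one phenol and one primary alcohol. The forward step needs the ring A hydroxyl to be the only free phenol and must displace at a β-branched primary carbon.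

26 to 25: no skeletal bond is cut; C2 is raised to the acyl level, with O1–C2 as a lactone bond. A carbonyl at C2 makes C3 acidic, which is what allows enolate chemistry and the trans correction. The reduction must be faster than enolisation or ring opening.

25 to 22 and 4 (through 23 and 24): C3–C4 and O1–C2 are cut. The cut removes ring C and both neighbouring stereocentres in one step and leaves a benzhydryl sulfone that already holds rings A, D, E and F, plus a simple arylacetic acid. The forward step must select one face of a planar methide at C4 and must acylate carbon, not the ring A oxygen.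

22 to 21, then to 18 and 9 (through 19 and 20): C4–S is cut, then the bond from C4 to ring D. Sulfinate is a leaving group that mild base expels. The carbinol comes from an aryl-metal and an aldehyde in which the C4–C4a bond and the ortho oxygen of ring A already exist, so the regiochemistry on ring A is not left to electrophilic substitution of a free phenol, which could occur para to the hydroxyl or twice. The demands are addition of an aryllithium to a phenoxide-bearing aldehyde, and sulfinate exchange without self-alkylation.

18 to 17 to 16: O1–C2 of ring E is cut, then the acetal on the ring F oxygen is restored. The ring closure is the same dependable primary-carbon etherification used for ring C. The acetal must come off without touching benzyl ethers, the aryl bromide or the stereocentre.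

16 to 15, then to 8 and 13 (through 14): C2 of ring E is raised to an imide and the bond from the stereocentre to the benzylic CH2 is cut. Auxiliary-controlled alkylation of an arylacetyl imide is a reliable entry to an α-aryl stereocentre. The acidic α-aryl centre must not epimerise during or after alkylation.

8 to 5 and 6 (through 7); 5 to 4; 4 to 2 to 1 (through 3): the N-acyl bond, the C–Br bond and the two-carbon chain are traced back. Compound 4 serves twice: directly as the ring B acid of the key step and, after bromination, as ring D. Bromination must go only to the position para to the benzyloxy group.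

13 to 11 to 10 to 9 (through 12): the benzylic C–Br bond, the alcohol and the acetal are traced back to 9, which also serves twice (ring F here, ring A in the carbinol step).

## Other disconnections considered

Alternative 1: The cut is at O1–C8a of the lactone, so ring C is traced to a five-membered ketone, (2S,3R)-6-(benzyloxy)-2-[2-(benzyloxy)-4-methoxyphenyl]-3-[4-(benzyloxy)-5-bromo-2-methoxyphenyl]-2,3-dihydro-1H-inden-1-one A1, used as the racemic trans compound. A Baeyer–Villiger monooxygenase with its reduced nicotinamide cofactor and air would insert oxygen between the carbonyl carbon and ring A of one enantiomer and give (3S,4R)-7-(benzyloxy)-3-[2-(benzyloxy)-4-methoxyphenyl]-4-[4-(benzyloxy)-5-bromo-2-methoxyphenyl]-3,4-dihydro-2H-chromen-2-one A2.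
- In favour: A1 is compact, its trans arrangement is thermodynamic, aryl migration is the usual preference of indanones, and the oxidant is air. A2 has the same lactone as 25, so the reduction and ether closure would be the same; on that point the alternative is equal. If a fitting enzyme exists, its absolute selectivity could exceed that of a small-molecule catalyst; on that point it could be better.
- Against: it is a resolution, and C3 of A1 cannot be epimerised, so at most half of A1 is usable. Migration of the secondary benzylic C2 competes and would give an isochromanone. A1, with three benzyl ethers and two ortho-substituted aryl groups, is far larger than ketones such enzymes usually accept.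
- Structure: A2 still lacks rings E and F. The whole auxiliary sequence would have to be run at the bromine after a base-sensitive lactone with an epimerisable C3 exists, or after ring C is finished. The chosen plan brings rings D, E and F in before the key step.
- Step economy: clearly worse, by roughly the length of the isoflavan sequence placed late and linearly.

Alternative 2: The cuts are O1–C8a and C4–C4a. Ring A would arrive as the aryne 1-(benzyloxy)-3-chloro-4,5-didehydrobenzene A4 and would expand the oxetane (2S,3S)-3-[2-(benzyloxy)-4-methoxyphenyl]-2-{4-(benzyloxy)-5-[(3S)-7-(benzyloxy)-3,4-dihydro-2H-chromen-3-yl]-2-methoxyphenyl}oxetane A3. The oxetane oxygen adds to the aryne, the benzylic C–O bond breaks, and the aryl anion captures C4. The product would be (3S,4S)-7-(benzyloxy)-4-{4-(benzyloxy)-5-[(3S)-7-(benzyloxy)-3,4-dihydro-2H-chromen-3-yl]-2-methoxyphenyl}-3-[2-(benzyloxy)-4-methoxyphenyl]-5-chloro-3,4-dihydro-2H-chromene A5. Its C4 descriptor differs from that of 27 only because chlorine raises the priority of ring A; the spatial arrangement is the same.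
- In favour: ring C is formed at its final oxidation level, so only one hydrogenolysis, which also removes chlorine, would follow. That is two steps fewer after the key step than the chosen plan; on that point the alternative is better. C3 never passes through an epimerisable stage; on that point it is at least equal.
- Against: the ring opens at the carbon bearing ring D to a cation stabilised by the ortho-methoxy and para-benzyloxy groups. C4 is then rebuilt from a planar cation with only the neighbouring C3 to guide it, and no catalyst. Proton transfer and fragmentation of the zwitterion compete. Ring expansion of an oxetane by an aryne lacks close precedent.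
- Preparation: A3 is a strained, acid-labile benzylic ether that is hard to make as one enantiomer. A4 needs a multistep precursor with a chlorine whose only role is to steer regiochemistry.
- Comparison: the chosen plan forms the stereogenic C3–C4 bond under catalyst control on the same kind of planar carbon. The alternative forms both bonds at ring A and leaves all stereochemistry to its precursor. It is shorter after the key step, but longer and less certain before it.

Alternative 3: The cuts are C4–C4a and O1–C2. Ring A would be benzene-1,3-diol A7, adding through the carbon para to one hydroxyl to the β-carbon of (2E)-2-[2-(benzyloxy)-4-methoxyphenyl]-3-{4-(benzyloxy)-5-[(3S)-7-(benzyloxy)-3,4-dihydro-2H-chromen-3-yl]-2-methoxyphenyl}-1-(1H-pyrazol-1-yl)prop-2-en-1-one A6 under a chiral Lewis acid (for example Cu(OTf)2 with a bis(oxazoline) ligand, divalent copper). The neighbouring hydroxyl then displaces the azole and gives (3S,4R)-4-{4-(benzyloxy)-5-[(3S)-7-(benzyloxy)-3,4-dihydro-2H-chromen-3-yl]-2-methoxyphenyl}-3-[2-(benzyloxy)-4-methoxyphenyl]-7-hydroxy-3,4-dihydro-2H-chromen-2-one A8.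
- In favour: A7 is the cheapest possible ring A and needs no protecting group, and the C3–C4 bond is first made as an alkene by a classical condensation. A8 carries the same lactone as 25, so the end-game has the same length; on that point it is equal. A6 should need about as many steps as 22; on that point it is equal or slightly better.
- Stereochemistry: C4 would be set by facial attack on a catalyst-bound planar carbon and C3 by protonation and equilibration. This is the same logic as the chosen plan, so it is equal in principle.
- Against: the β-carbon of A6 carries ring D, whose donors make it a poor electrophile. The α-aryl group twists the acceptor and crowds the chelating catalyst; catalytic asymmetric additions of phenols of this kind are established for acceptors without an α-substituent. O-acylation of A7, double alkylation and attack between the two hydroxyls compete. The second free phenol of A8 would compete in the later ether closure.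
- Comparison: the chosen plan pairs a strong carbon nucleophile with an electrophile that the same donor groups make easy to generate. Alternative 3 asks a weak electrophile to react with a neutral arene.

Key step: step 14

Remark on the structures: sulfone 22, acid 4 and lactone 25 were checked atom by atom against the target. Constitution and configuration agree ((3S,4R) in ring C, trans; (3S) in ring E), so no structure is altered. The improvements are the regiodefined assembly of 22 and pre-formation of the quinone methide before it meets the acyl donor.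

Assumptions: carbinol 21 and sulfone 22 are used as mixtures of both epimers at the future C4, because this centre becomes planar in 24. HyperBTM, that is cis-3-isopropyl-2-phenyl-3,4-dihydro-2H-benzo[4,5]thiazolo[3,2-a]pyrimidine, is used as the enantiomer that gives lactone 25 as drawn, and is taken to follow the accepted model of attack anti to its 2-phenyl group.

## Route

Step 1
Reactants: 1 1-(2-hydroxy-4-methoxyphenyl)ethan-1-one
Product: 2 1-[2-(benzyloxy)-4-methoxyphenyl]ethan-1-one
Conditions: BnBr, K2CO3, DMF, 60 °C
Reagents that add atoms: benzyl bromide, BrCc1ccccc1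
Why: Williamson ether synthesis; carbonate in a dipolar solvent breaks the hydrogen bond of the ortho-hydroxy ketone and the phenoxide is O-benzylated.

Step 2
Reactants: 2 1-[2-(benzyloxy)-4-methoxyphenyl]ethan-1-one
Product: 4 2-[2-(benzyloxy)-4-methoxyphenyl]acetic acid, via thiomorpholide 3 (not isolated)
Conditions: S8, morpholine, 130 °C; then NaOH, EtOH–H2O, reflux; aq. HCl
Reagents that add atoms: sodium hydroxide, [Na+].[OH-], and water, O (the two carboxyl oxygens of 4); sulfur, S1SSSSSSS1, and morpholine, C1COCCN1 (atoms kept only in 3)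
Why: Willgerodt–Kindler reaction moves the oxidised carbon to the chain terminus as the thioamide, and alkaline hydrolysis gives the arylacetic acid; aryl benzyl and methyl ethers tolerate both stages.

Step 3
Reactants: 4 2-[2-(benzyloxy)-4-methoxyphenyl]acetic acid
Product: 5 2-[2-(benzyloxy)-5-bromo-4-methoxyphenyl]acetic acid
Conditions: NBS, MeCN, 0 °C to rt
Reagents that add atoms: N-bromosuccinimide, O=C1CCC(=O)N1Br
Why: Electrophilic aromatic bromination; the position para to the benzyloxy and ortho to the methoxy group is the most activated and least hindered, the position between the two oxygens is shielded, and ionic conditions spare the benzylic CH2.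

Step 4
Reactants: 5 2-[2-(benzyloxy)-5-bromo-4-methoxyphenyl]acetic acid; 6 (4S)-4-benzyl-1,3-oxazolidin-2-one
Product: 8 (4S)-4-benzyl-3-{[2-(benzyloxy)-5-bromo-4-methoxyphenyl]acetyl}-1,3-oxazolidin-2-one, via mixed pivalic anhydride 7 (not isolated)
Conditions: t-BuCOCl, Et3N, THF, −20 °C; then 6, LiCl, rt
Reagents that add atoms: none
Why: N-acylation of the oxazolidinone through the mixed anhydride, with attack at the less hindered arylacetyl carbonyl; the auxiliary stereocentre is not involved.

Step 5
Reactants: 9 4-(benzyloxy)-2-hydroxybenzaldehyde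
Product: 10 4-(benzyloxy)-2-(methoxymethoxy)benzaldehyde
Conditions: MeOCH2Cl, i-Pr2NEt, CH2Cl2, 0 °C to rt
Reagents that add atoms: chloromethyl methyl ether, COCCl
Why: Acetal protection of the acidic salicylaldehyde hydroxyl; the methoxymethyl ether survives enolate and hydride steps and is later removed by acid without loss of benzyl ethers.

Step 6
Reactants: 10 4-(benzyloxy)-2-(methoxymethoxy)benzaldehyde
Product: 11 [4-(benzyloxy)-2-(methoxymethoxy)phenyl]methanol
Conditions: NaBH4, MeOH–THF, 0 °C
Reagents that add atoms: none
Why: Borohydride reduction of an aryl aldehyde; nothing else in the molecule is reducible.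

Step 7
Reactants: 11 [4-(benzyloxy)-2-(methoxymethoxy)phenyl]methanol
Product: 13 4-(benzyloxy)-1-(bromomethyl)-2-(methoxymethoxy)benzene, via benzylic mesylate 12 (not isolated)
Conditions: MsCl, Et3N, THF, 0 °C; then LiBr, rt
Reagents that add atoms: lithium bromide, [Li+].[Br-]
Why: Sulfonylation followed by bromide displacement under non-acidic conditions keeps the acetal intact; the electron-rich benzylic bromide is used at once without storage.

Step 8
Reactants: 8 (4S)-4-benzyl-3-{[2-(benzyloxy)-5-bromo-4-methoxyphenyl]acetyl}-1,3-oxazolidin-2-one; 13 4-(benzyloxy)-1-(bromomethyl)-2-(methoxymethoxy)benzene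
Product: 15 (4S)-4-benzyl-3-{(2S)-3-[4-(benzyloxy)-2-(methoxymethoxy)phenyl]-2-[2-(benzyloxy)-5-bromo-4-methoxyphenyl]propanoyl}-1,3-oxazolidin-2-one, via sodium enolate 14 (not isolated)
Conditions: NaN(SiMe3)2, THF, −78 °C; then 13, −78 to −40 °C; AcOH quench
Reagents that add atoms: none
Why: Evans asymmetric alkylation; the chelated (Z)-sodium enolate is shielded on one face by the benzyl group of the (4S) auxiliary and the bromide enters from the other, which sets (2S). A slight deficit of base and a cold acidic quench protect the acidic α-aryl centre from epimerisation.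

Step 9
Reactants: 15 (4S)-4-benzyl-3-{(2S)-3-[4-(benzyloxy)-2-(methoxymethoxy)phenyl]-2-[2-(benzyloxy)-5-bromo-4-methoxyphenyl]propanoyl}-1,3-oxazolidin-2-one
Product: 16 (2S)-3-[4-(benzyloxy)-2-(methoxymethoxy)phenyl]-2-[2-(benzyloxy)-5-bromo-4-methoxyphenyl]propan-1-ol
Conditions: LiBH4, MeOH (1 equiv), THF, 0 °C
Reagents that add atoms: none
Why: Reductive cleavage of the imide at the exocyclic carbonyl; the medium is not basic enough to epimerise the stereocentre, the aryl bromide and ethers are inert, and the auxiliary is recovered.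

Step 10
Reactants: 16 (2S)-3-[4-(benzyloxy)-2-(methoxymethoxy)phenyl]-2-[2-(benzyloxy)-5-bromo-4-methoxyphenyl]propan-1-ol
Product: 17 5-(benzyloxy)-2-{(2S)-2-[2-(benzyloxy)-5-bromo-4-methoxyphenyl]-3-hydroxypropyl}phenol
Conditions: HCl (aq.), MeOH, 50 °C
Reagents that add atoms: none
Why: Acid-catalysed acetal exchange with methanol frees the phenol; benzyl ethers, aryl bromide and the primary alcohol are stable to dilute acid.

Step 11
Reactants: 17 5-(benzyloxy)-2-{(2S)-2-[2-(benzyloxy)-5-bromo-4-methoxyphenyl]-3-hydroxypropyl}phenol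
Product: 18 (3S)-7-(benzyloxy)-3-[2-(benzyloxy)-5-bromo-4-methoxyphenyl]-3,4-dihydro-2H-chromene
Conditions: PPh3, DIAD, THF, 0 °C to rt
Reagents that add atoms: none
Why: Intramolecular Mitsunobu etherification; the primary alcohol is activated and displaced by the only phenol in a 6-exo-tet closure of ring E, and the stereocentre is not at the reacting carbon.

Step 12
Reactants: 18 (3S)-7-(benzyloxy)-3-[2-(benzyloxy)-5-bromo-4-methoxyphenyl]-3,4-dihydro-2H-chromene; 9 4-(benzyloxy)-2-hydroxybenzaldehyde
Product: 21 5-(benzyloxy)-2-[{4-(benzyloxy)-5-[(3S)-7-(benzyloxy)-3,4-dihydro-2H-chromen-3-yl]-2-methoxyphenyl}(hydroxy)methyl]phenol (both epimers at the carbinol carbon), via aryllithium 19 (not isolated), via sodium phenolate 20 (not isolated)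
Conditions: 18, n-BuLi, THF, −78 °C; 9, NaH, THF, 0 °C; 19 into 20, −78 to 0 °C; aq. NH4Cl
Reagents that add atoms: none
Why: Bromine–lithium exchange, then 1,2-addition of the aryllithium (stabilised by its ortho-methoxy group) to the aldehyde, the standard entry to ortho-hydroxybenzhydrols. The phenol is deprotonated beforehand so that one equivalent of 19 suffices, and the position of ring A is fixed by the aldehyde itself.

Step 13
Reactants: 21 5-(benzyloxy)-2-[{4-(benzyloxy)-5-[(3S)-7-(benzyloxy)-3,4-dihydro-2H-chromen-3-yl]-2-methoxyphenyl}(hydroxy)methyl]phenol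
Product: 22 5-(benzyloxy)-2-[{4-(benzyloxy)-5-[(3S)-7-(benzyloxy)-3,4-dihydro-2H-chromen-3-yl]-2-methoxyphenyl}(4-methylbenzenesulfonyl)methyl]phenol (both epimers at the sulfonyl carbon)
Conditions: p-TolSO2Na, HCO2H, CH2Cl2–H2O, rt; isolated by crystallisation
Reagents that add atoms: sodium 4-methylbenzenesulfinate, [Na+].Cc1ccc(cc1)S(=O)[O-]
Why: Acid-promoted SN1 substitution of the doubly activated benzhydrol; the sulfinate is alkylated at sulfur to give the sulfone, which is the usual base-triggered precursor of ortho-quinone methides. A mild acid and excess sulfinate are chosen to outrun self-alkylation.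

Step 14
Reactants: 22 5-(benzyloxy)-2-[{4-(benzyloxy)-5-[(3S)-7-(benzyloxy)-3,4-dihydro-2H-chromen-3-yl]-2-methoxyphenyl}(4-methylbenzenesulfonyl)methyl]phenol; 4 2-[2-(benzyloxy)-4-methoxyphenyl]acetic acid
Product: 25 (3S,4R)-7-(benzyloxy)-4-{4-(benzyloxy)-5-[(3S)-7-(benzyloxy)-3,4-dihydro-2H-chromen-3-yl]-2-methoxyphenyl}-3-[2-(benzyloxy)-4-methoxyphenyl]-3,4-dihydro-2H-chromen-2-one, via mixed pivalic anhydride 23 (not isolated), via ortho-quinone methide 24 (not isolated)
Conditions: 22, Cs2CO3, CH2Cl2, rt, filtered (24); 4, t-BuCOCl, i-Pr2NEt, CH2Cl2, 0 °C (23); 24 into 23 with HyperBTM (10 mol %, the enantiomer that delivers the (3S,4R) product), i-Pr2NEt, −20 °C to rt; then DBU (0.2 equiv), rt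
Reagents that add atoms: none
Why: The isothiourea is N-acylated by 23 and pivalate deprotonates the acyl ammonium to the (Z)-ammonium enolate, held planar by the 1,5 oxygen–sulfur contact; the enolate carbon adds to the methide carbon of 24 (C3–C4) and the phenoxide so formed attacks the acyl ammonium (O1–C2), releasing the catalyst. The closest known reaction type is the isothiourea-catalysed Michael addition–lactonisation (formal [4+2] annulation) of arylacetic acid-derived ammonium enolates with ortho-quinone methides to 3,4-dihydrocoumarins. Ring C closes by 6-exo-trig lactonisation. C3 is set because the enolate reacts on the face remote from the pseudo-axial 2-phenyl group of the catalyst, which for the chosen enantiomer should be the (3S) face; because C3 is α to the lactone carbonyl, DBU then brings any cis isomer to the more stable trans arrangement. C4 is set when that enolate face selects one face of the planar (E)-methide; the anti topicity usual for this catalyst class, with ring D turned away from the catalyst, should give (4R), and this centre cannot epimerise afterwards. The step needs face selectivity at C4 and acylation at carbon instead of the ring A oxygen. The para-benzyloxy and ortho-methoxy groups of ring D make the methide form under mild base and persist, so it is generated and freed from sulfinate before it meets 23, and the low temperature keeps uncatalysed ketene cycloaddition behind. The (3S) centre of ring E is meta on ring D and should not bias the faces; the products are diastereomers, so a minor isomer is separable.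

Step 15
Reactants: 25 (3S,4R)-7-(benzyloxy)-4-{4-(benzyloxy)-5-[(3S)-7-(benzyloxy)-3,4-dihydro-2H-chromen-3-yl]-2-methoxyphenyl}-3-[2-(benzyloxy)-4-methoxyphenyl]-3,4-dihydro-2H-chromen-2-one
Product: 26 5-(benzyloxy)-2-[(1R,2S)-1-{4-(benzyloxy)-5-[(3S)-7-(benzyloxy)-3,4-dihydro-2H-chromen-3-yl]-2-methoxyphenyl}-2-[2-(benzyloxy)-4-methoxyphenyl]-3-hydroxypropyl]phenol
Conditions: LiAlH4, THF, 0 °C; aq. KNaC4H4O6 work-up
Reagents that add atoms: none
Why: Hydride reduction of the aryl lactone to a phenol and a primary alcohol; reduction is faster than enolisation, and the trans isomer is already the stable one, so C3 is retained and C4 is untouched.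

Step 16
Reactants: 26 5-(benzyloxy)-2-[(1R,2S)-1-{4-(benzyloxy)-5-[(3S)-7-(benzyloxy)-3,4-dihydro-2H-chromen-3-yl]-2-methoxyphenyl}-2-[2-(benzyloxy)-4-methoxyphenyl]-3-hydroxypropyl]phenol
Product: 27 (3S,4R)-7-(benzyloxy)-4-{4-(benzyloxy)-5-[(3S)-7-(benzyloxy)-3,4-dihydro-2H-chromen-3-yl]-2-methoxyphenyl}-3-[2-(benzyloxy)-4-methoxyphenyl]-3,4-dihydro-2H-chromene
Conditions: PPh3, DIAD, THF, 0 °C to rt
Reagents that add atoms: none
Why: Intramolecular Mitsunobu etherification; the ring A hydroxyl is the only free phenol and displaces the activated primary alcohol in a 6-exo-tet closure (O1–C2), so neither stereocentre is touched.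

Step 17
Reactants: 27 (3S,4R)-7-(benzyloxy)-4-{4-(benzyloxy)-5-[(3S)-7-(benzyloxy)-3,4-dihydro-2H-chromen-3-yl]-2-methoxyphenyl}-3-[2-(benzyloxy)-4-methoxyphenyl]-3,4-dihydro-2H-chromene
Product: 28 (3S,4R)-4-{4-hydroxy-5-[(3S)-7-hydroxy-3,4-dihydro-2H-chromen-3-yl]-2-methoxyphenyl}-3-(2-hydroxy-4-methoxyphenyl)-3,4-dihydro-2H-chromen-7-ol
Conditions: H2 (1 atm), Pd/C, EtOAc–MeOH, rt
Reagents that add atoms: none
Why: Catalytic hydrogenolysis of four aryl benzyl ethers; the chroman C–O bonds are alkyl aryl ethers and C4 bears no heteroatom, so nothing else should be cleaved. The product is handled under inert gas.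

## Compound list

1 | 1-(2-hydroxy-4-methoxyphenyl)ethan-1-one | COc1ccc(C(C)=O)c(O)c1 | starting material
2 | 1-[2-(benzyloxy)-4-methoxyphenyl]ethan-1-one | COc1ccc(C(C)=O)c(OCc2ccccc2)c1 | intermediate
3 | 2-[2-(benzyloxy)-4-methoxyphenyl]-1-(morpholin-4-yl)ethane-1-thione | COc1ccc(CC(=S)N2CCOCC2)c(OCc2ccccc2)c1 | intermediate (not isolated)
4 | 2-[2-(benzyloxy)-4-methoxyphenyl]acetic acid | COc1ccc(CC(=O)O)c(OCc2ccccc2)c1 | intermediate
5 | 2-[2-(benzyloxy)-5-bromo-4-methoxyphenyl]acetic acid | COc1cc(OCc2ccccc2)c(CC(=O)O)cc1Br | intermediate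
6 | (4S)-4-benzyl-1,3-oxazolidin-2-one | O=C1N[C@@H](Cc2ccccc2)CO1 | starting material
7 | 2-[2-(benzyloxy)-5-bromo-4-methoxyphenyl]acetic 2,2-dimethylpropanoic anhydride | COc1cc(OCc2ccccc2)c(CC(=O)OC(=O)C(C)(C)C)cc1Br | intermediate (not isolated)
8 | (4S)-4-benzyl-3-{[2-(benzyloxy)-5-bromo-4-methoxyphenyl]acetyl}-1,3-oxazolidin-2-one | COc1cc(OCc2ccccc2)c(CC(=O)N2C(=O)OC[C@@H]2Cc2ccccc2)cc1Br | intermediate
9 | 4-(benzyloxy)-2-hydroxybenzaldehyde | O=Cc1ccc(OCc2ccccc2)cc1O | starting material
10 | 4-(benzyloxy)-2-(methoxymethoxy)benzaldehyde | COCOc1cc(OCc2ccccc2)ccc1C=O | intermediate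
11 | [4-(benzyloxy)-2-(methoxymethoxy)phenyl]methanol | COCOc1cc(OCc2ccccc2)ccc1CO | intermediate
12 | [4-(benzyloxy)-2-(methoxymethoxy)phenyl]methyl methanesulfonate | COCOc1cc(OCc2ccccc2)ccc1COS(C)(=O)=O | intermediate (not isolated)
13 | 4-(benzyloxy)-1-(bromomethyl)-2-(methoxymethoxy)benzene | COCOc1cc(OCc2ccccc2)ccc1CBr | intermediate
14 | sodium (Z)-enolate of 8 | COc1cc(OCc2ccccc2)c(/C=C(\[O-])N2C(=O)OC[C@@H]2Cc2ccccc2)cc1Br.[Na+] | intermediate (not isolated)
15 | (4S)-4-benzyl-3-{(2S)-3-[4-(benzyloxy)-2-(methoxymethoxy)phenyl]-2-[2-(benzyloxy)-5-bromo-4-methoxyphenyl]propanoyl}-1,3-oxazolidin-2-one | COCOc1cc(OCc2ccccc2)ccc1C[C@H](C(=O)N1C(=O)OC[C@@H]1Cc1ccccc1)c1cc(Br)c(OC)cc1OCc1ccccc1 | intermediate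
16 | (2S)-3-[4-(benzyloxy)-2-(methoxymethoxy)phenyl]-2-[2-(benzyloxy)-5-bromo-4-methoxyphenyl]propan-1-ol | COCOc1cc(OCc2ccccc2)ccc1C[C@H](CO)c1cc(Br)c(OC)cc1OCc1ccccc1 | intermediate
17 | 5-(benzyloxy)-2-{(2S)-2-[2-(benzyloxy)-5-bromo-4-methoxyphenyl]-3-hydroxypropyl}phenol | Oc1cc(OCc2ccccc2)ccc1C[C@H](CO)c1cc(Br)c(OC)cc1OCc1ccccc1 | intermediate
18 | (3S)-7-(benzyloxy)-3-[2-(benzyloxy)-5-bromo-4-methoxyphenyl]-3,4-dihydro-2H-chromene | COc1cc(OCc2ccccc2)c([C@H]2COc3cc(OCc4ccccc4)ccc3C2)cc1Br | intermediate
19 | {4-(benzyloxy)-5-[(3S)-7-(benzyloxy)-3,4-dihydro-2H-chromen-3-yl]-2-methoxyphenyl}lithium | COc1cc(OCc2ccccc2)c([C@H]2COc3cc(OCc4ccccc4)ccc3C2)cc1[Li] | intermediate (not isolated)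
20 | sodium 5-(benzyloxy)-2-formylphenolate | O=Cc1ccc(OCc2ccccc2)cc1[O-].[Na+] | intermediate (not isolated)
21 | 5-(benzyloxy)-2-[{4-(benzyloxy)-5-[(3S)-7-(benzyloxy)-3,4-dihydro-2H-chromen-3-yl]-2-methoxyphenyl}(hydroxy)methyl]phenol, both carbinol epimers | COc1cc(OCc2ccccc2)c([C@H]2COc3cc(OCc4ccccc4)ccc3C2)cc1C(O)c1ccc(OCc2ccccc2)cc1O | intermediate
22 | 5-(benzyloxy)-2-[{4-(benzyloxy)-5-[(3S)-7-(benzyloxy)-3,4-dihydro-2H-chromen-3-yl]-2-methoxyphenyl}(4-methylbenzenesulfonyl)methyl]phenol, both epimers at the sulfonyl carbon | COc1cc(OCc2ccccc2)c([C@H]2COc3cc(OCc4ccccc4)ccc3C2)cc1C(c1ccc(OCc2ccccc2)cc1O)S(=O)(=O)c1ccc(C)cc1 | intermediate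
23 | 2-[2-(benzyloxy)-4-methoxyphenyl]acetic 2,2-dimethylpropanoic anhydride | COc1ccc(CC(=O)OC(=O)C(C)(C)C)c(OCc2ccccc2)c1 | intermediate (not isolated)
24 | (6E)-3-(benzyloxy)-6-({4-(benzyloxy)-5-[(3S)-7-(benzyloxy)-3,4-dihydro-2H-chromen-3-yl]-2-methoxyphenyl}methylidene)cyclohexa-2,4-dien-1-one | COc1cc(OCc2ccccc2)c([C@H]2COc3cc(OCc4ccccc4)ccc3C2)cc1/C=C1\C=CC(OCc2ccccc2)=CC1=O | intermediate (not isolated)
25 | (3S,4R)-7-(benzyloxy)-4-{4-(benzyloxy)-5-[(3S)-7-(benzyloxy)-3,4-dihydro-2H-chromen-3-yl]-2-methoxyphenyl}-3-[2-(benzyloxy)-4-methoxyphenyl]-3,4-dihydro-2H-chromen-2-one | COc1ccc([C@H]2C(=O)Oc3cc(OCc4ccccc4)ccc3[C@@H]2c2cc([C@H]3COc4cc(OCc5ccccc5)ccc4C3)c(OCc3ccccc3)cc2OC)c(OCc2ccccc2)c1 | intermediate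
26 | 5-(benzyloxy)-2-[(1R,2S)-1-{4-(benzyloxy)-5-[(3S)-7-(benzyloxy)-3,4-dihydro-2H-chromen-3-yl]-2-methoxyphenyl}-2-[2-(benzyloxy)-4-methoxyphenyl]-3-hydroxypropyl]phenol | COc1ccc([C@@H](CO)[C@H](c2ccc(OCc3ccccc3)cc2O)c2cc([C@H]3COc4cc(OCc5ccccc5)ccc4C3)c(OCc3ccccc3)cc2OC)c(OCc2ccccc2)c1 | intermediate
27 | (3S,4R)-7-(benzyloxy)-4-{4-(benzyloxy)-5-[(3S)-7-(benzyloxy)-3,4-dihydro-2H-chromen-3-yl]-2-methoxyphenyl}-3-[2-(benzyloxy)-4-methoxyphenyl]-3,4-dihydro-2H-chromene | COc1ccc([C@H]2COc3cc(OCc4ccccc4)ccc3[C@@H]2c2cc([C@H]3COc4cc(OCc5ccccc5)ccc4C3)c(OCc3ccccc3)cc2OC)c(OCc2ccccc2)c1 | intermediate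
28 | (3S,4R)-4-{4-hydroxy-5-[(3S)-7-hydroxy-3,4-dihydro-2H-chromen-3-yl]-2-methoxyphenyl}-3-(2-hydroxy-4-methoxyphenyl)-3,4-dihydro-2H-chromen-7-ol | COc1ccc([C@H]2COc3cc(O)ccc3[C@@H]2c2cc([C@H]3COc4cc(O)ccc4C3)c(O)cc2OC)c(O)c1 | target

## Step count and risks

Total step count: 17. Longest linear sequence: 14 steps (1, 2, 4, 5, 8, 15, 16, 17, 18, 21, 22, 25, 26, 27, 28); steps 5 to 7 form a three-step branch that joins at step 8.

Step 14 (key step).
- Most likely failure: erosion of facial selectivity at C4. That selectivity is the product of enolate-face control by the catalyst and of the syn or anti topicity toward the methide. Because C3 is equilibrated afterwards, a cis adduct would end as the trans isomer with both centres inverted.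
- Should a trial show that the cis diad is the kinetic one, the catalyst enantiomer that first gives the C3 epimer of 25 would be the correct choice, because it sets (4R) and DBU then corrects C3.
- A second process is slow addition, caused by congestion between two ortho-substituted aryl groups and by the donor-stabilised methide, which would let uncatalysed ketene cycloaddition compete.
- Fallback, from 4 and 22, returning at 25: 4 is converted with 6, as in step 4, into (4S)-4-benzyl-3-{[2-(benzyloxy)-4-methoxyphenyl]acetyl}-1,3-oxazolidin-2-one F1. Its sodium enolate (NaN(SiMe3)2, THF, −78 °C) is added to pre-formed 24. The auxiliary, which should favour the same (S) enolate face as in step 8, directs the addition to (4S)-4-benzyl-3-[(2S,3R)-3-[4-(benzyloxy)-2-hydroxyphenyl]-3-{4-(benzyloxy)-5-[(3S)-7-(benzyloxy)-3,4-dihydro-2H-chromen-3-yl]-2-methoxyphenyl}-2-[2-(benzyloxy)-4-methoxyphenyl]propanoyl]-1,3-oxazolidin-2-one F2. Its phenoxide should close onto the imide on warming with K2CO3, releasing 6 and giving 25; a minor diastereomer is removed by chromatography.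

Step 13.
- Most likely failure: ionisation of the very electron-rich benzhydrol outruns capture by sulfinate and leads to Friedel–Crafts self-alkylation, or the sulfone reverts on silica.
- Fallback, from 21, returning at 24: the phenol of 21 is acylated selectively (Boc2O, i-Pr2NEt, CH2Cl2, 0 °C) to tert-butyl 5-(benzyloxy)-2-[{4-(benzyloxy)-5-[(3S)-7-(benzyloxy)-3,4-dihydro-2H-chromen-3-yl]-2-methoxyphenyl}(hydroxy)methyl]phenyl carbonate F3. Deprotonation of the carbinol (t-BuMgCl, THF, −78 °C to rt) should make the carbonate migrate to the benzhydryl oxygen and leave as tert-butyl carbonate, giving 24 without any acid. The solution of 24 then enters step 14.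

Step 12.
- Most likely failure: sluggish addition to the phenoxide-bearing, para-alkoxy aldehyde, so that the aryllithium is protonated on work-up (net loss of bromine), or incomplete exchange.
- Fallback, from 18, returning at 21, with the polarity reversed: bromine–lithium exchange and DMF give 4-(benzyloxy)-5-[(3S)-7-(benzyloxy)-3,4-dihydro-2H-chromen-3-yl]-2-methoxybenzaldehyde F4. Purchased 3-(benzyloxy)phenol is converted with EtMgBr into bromomagnesium 3-(benzyloxy)phenolate F5. In toluene at rt, F5 should add to F4 through a chelated six-membered transition state, only at the ortho position para to the benzyloxy group, giving 21.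

Step 16.
- Most likely failure: slow displacement at the β-branched primary carbon beside two aryl-bearing carbons, so that the activated alcohol is diverted to alkylation of the hydrazide by-product or to elimination.
- Fallback, from 25, returning at 27, with no substitution at C2: i-Bu2AlH (CH2Cl2, −78 °C) reduces 25 to the lactol (3S,4R)-7-(benzyloxy)-4-{4-(benzyloxy)-5-[(3S)-7-(benzyloxy)-3,4-dihydro-2H-chromen-3-yl]-2-methoxyphenyl}-3-[2-(benzyloxy)-4-methoxyphenyl]-3,4-dihydro-2H-chromen-2-ol F6. Ionic hydrogenation (Et3SiH, BF3·OEt2, CH2Cl2, −78 °C) reduces the oxocarbenium ion to 27. Excess silane and low temperature are used so that hydride delivery outruns loss of the C3 proton.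

## Further compounds

F1 | step 14 | (4S)-4-benzyl-3-{[2-(benzyloxy)-4-methoxyphenyl]acetyl}-1,3-oxazolidin-2-one | COc1ccc(CC(=O)N2C(=O)OC[C@@H]2Cc2ccccc2)c(OCc2ccccc2)c1
F2 | step 14 | (4S)-4-benzyl-3-[(2S,3R)-3-[4-(benzyloxy)-2-hydroxyphenyl]-3-{4-(benzyloxy)-5-[(3S)-7-(benzyloxy)-3,4-dihydro-2H-chromen-3-yl]-2-methoxyphenyl}-2-[2-(benzyloxy)-4-methoxyphenyl]propanoyl]-1,3-oxazolidin-2-one | COc1ccc([C@@H](C(=O)N2C(=O)OC[C@@H]2Cc2ccccc2)[C@H](c2ccc(OCc3ccccc3)cc2O)c2cc([C@H]3COc4cc(OCc5ccccc5)ccc4C3)c(OCc3ccccc3)cc2OC)c(OCc2ccccc2)c1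
F3 | step 13 | tert-butyl 5-(benzyloxy)-2-[{4-(benzyloxy)-5-[(3S)-7-(benzyloxy)-3,4-dihydro-2H-chromen-3-yl]-2-methoxyphenyl}(hydroxy)methyl]phenyl carbonate | COc1cc(OCc2ccccc2)c([C@H]2COc3cc(OCc4ccccc4)ccc3C2)cc1C(O)c1ccc(OCc2ccccc2)cc1OC(=O)OC(C)(C)C
F4 | step 12 | 4-(benzyloxy)-5-[(3S)-7-(benzyloxy)-3,4-dihydro-2H-chromen-3-yl]-2-methoxybenzaldehyde | COc1cc(OCc2ccccc2)c([C@H]2COc3cc(OCc4ccccc4)ccc3C2)cc1C=O
F5 | step 12 | bromomagnesium 3-(benzyloxy)phenolate | [Mg+2].[Br-].[O-]c1cccc(OCc2ccccc2)c1
F6 | step 16 | (3S,4R)-7-(benzyloxy)-4-{4-(benzyloxy)-5-[(3S)-7-(benzyloxy)-3,4-dihydro-2H-chromen-3-yl]-2-methoxyphenyl}-3-[2-(benzyloxy)-4-methoxyphenyl]-3,4-dihydro-2H-chromen-2-ol (both anomers) | COc1ccc([C@H]2C(O)Oc3cc(OCc4ccccc4)ccc3[C@@H]2c2cc([C@H]3COc4cc(OCc5ccccc5)ccc4C3)c(OCc3ccccc3)cc2OC)c(OCc2ccccc2)c1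
A1 | alternative 1 | (2S,3R)-6-(benzyloxy)-2-[2-(benzyloxy)-4-methoxyphenyl]-3-[4-(benzyloxy)-5-bromo-2-methoxyphenyl]-2,3-dihydro-1H-inden-1-one | COc1ccc([C@H]2C(=O)c3cc(OCc4ccccc4)ccc3[C@@H]2c2cc(Br)c(OCc3ccccc3)cc2OC)c(OCc2ccccc2)c1
A2 | alternative 1 | (3S,4R)-7-(benzyloxy)-3-[2-(benzyloxy)-4-methoxyphenyl]-4-[4-(benzyloxy)-5-bromo-2-methoxyphenyl]-3,4-dihydro-2H-chromen-2-one | COc1ccc([C@H]2C(=O)Oc3cc(OCc4ccccc4)ccc3[C@@H]2c2cc(Br)c(OCc3ccccc3)cc2OC)c(OCc2ccccc2)c1
A3 | alternative 2 | (2S,3S)-3-[2-(benzyloxy)-4-methoxyphenyl]-2-{4-(benzyloxy)-5-[(3S)-7-(benzyloxy)-3,4-dihydro-2H-chromen-3-yl]-2-methoxyphenyl}oxetane | COc1ccc([C@H]2CO[C@@H]2c2cc([C@H]3COc4cc(OCc5ccccc5)ccc4C3)c(OCc3ccccc3)cc2OC)c(OCc2ccccc2)c1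
A4 | alternative 2 | 1-(benzyloxy)-3-chloro-4,5-didehydrobenzene | ClC1=CC(OCc2ccccc2)=CC#C1
A5 | alternative 2 | (3S,4S)-7-(benzyloxy)-4-{4-(benzyloxy)-5-[(3S)-7-(benzyloxy)-3,4-dihydro-2H-chromen-3-yl]-2-methoxyphenyl}-3-[2-(benzyloxy)-4-methoxyphenyl]-5-chloro-3,4-dihydro-2H-chromene | COc1ccc([C@H]2COc3cc(OCc4ccccc4)cc(Cl)c3[C@@H]2c2cc([C@H]3COc4cc(OCc5ccccc5)ccc4C3)c(OCc3ccccc3)cc2OC)c(OCc2ccccc2)c1
A6 | alternative 3 | (2E)-2-[2-(benzyloxy)-4-methoxyphenyl]-3-{4-(benzyloxy)-5-[(3S)-7-(benzyloxy)-3,4-dihydro-2H-chromen-3-yl]-2-methoxyphenyl}-1-(1H-pyrazol-1-yl)prop-2-en-1-one | COc1ccc(/C(C(=O)n2cccn2)=C\c2cc([C@H]3COc4cc(OCc5ccccc5)ccc4C3)c(OCc3ccccc3)cc2OC)c(OCc2ccccc2)c1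
A7 | alternative 3 | benzene-1,3-diol | Oc1cccc(O)c1
A8 | alternative 3 | (3S,4R)-4-{4-(benzyloxy)-5-[(3S)-7-(benzyloxy)-3,4-dihydro-2H-chromen-3-yl]-2-methoxyphenyl}-3-[2-(benzyloxy)-4-methoxyphenyl]-7-hydroxy-3,4-dihydro-2H-chromen-2-one | COc1ccc([C@H]2C(=O)Oc3cc(O)ccc3[C@@H]2c2cc([C@H]3COc4cc(OCc5ccccc5)ccc4C3)c(OCc3ccccc3)cc2OC)c(OCc2ccccc2)c1
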